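**Plan**

Labels: ring C1 = quaternary carbon (CH2OH, homofarnesyl = (3E,7E)-4,8,12-trimethyltrideca-3,7,11-trienyl), C2 = CH (3-hydroxypropyl arm), C3 = alkylidene carbon, C4 and C5 = CH2, C6 = C(CH3)OH; Cα = α-carbon of the enal.
Enabling feature: C6(OH)–C1(CH2OH) is the retron of a 2,3-epoxy alcohol opened at its hydroxymethyl-bearing carbon. C2–C3 with the oxygen-terminated three-carbon arm is a latent 6-alkyl-3,4-dihydro-2H-pyran (arm oxygen on C3) whose nucleophilic β-carbon is C2, and the enal is the retro-oxa-Michael product of this temporary pyran ring.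
Cuts: C3=Cα (retro-oxa-Michael back to the pyran); then C3–Cα and ring bond C1–C2 together in one cascade; then C3–C4 (B-alkyl Suzuki), C5–C6 (Stille) and C1–side chain (acetoacetate alkylation).
Forward: farnesol → homofarnesyl iodide → tetrasubstituted Z-allylic alcohol carrying the dihydropyran → oxirane → strain-release opening closes the only carbocycle last → pyran opened → desilylation.
Stereochemistry: C1 and C6 come from Sharpless epoxidation of a geometrically pure olefin (anti opening at C1). C2 comes from a chair closure with the ring-locked enol ether. The chain E-olefins come from farnesol, and the Z-enal from allylic strain in the elimination.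

Key step: step 14

Assumption: commercial (2E,6E)-farnesol of high isomeric purity is used, and the Z-enal (formyl cis to C2) is taken to be the more stable geometric isomer.

**Step 1**
Reactants: 1 (2E,6E)-farnesol
Product: 2 (2E,6E)-farnesal
Conditions: TEMPO (cat.), PhI(OAc)2, CH2Cl2, rt
Reagents that add atoms: none
Why: Oxoammonium (TEMPO) oxidation of a primary allylic alcohol stops at the enal and neither attacks nor isomerises the trisubstituted olefins.

**Step 2**
Reactants: 2 (2E,6E)-farnesal
Product: 3 (3E,7E)-4,8,12-trimethyltrideca-1,3,7,11-tetraene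
Conditions: Ph3PCH3Br, n-BuLi, THF, 0 °C; then 2, −78 °C → rt
Reagents that add atoms: methyltriphenylphosphonium bromide, C[P+](c1ccccc1)(c1ccccc1)c1ccccc1.[Br-]
Why: Wittig methylenation with the non-stabilised ylide converts the enal into the terminal 1,3-diene without touching the E-olefins.

**Step 3**
Reactants: 3 (3E,7E)-4,8,12-trimethyltrideca-1,3,7,11-tetraene
Product: 5 (3E,7E)-homofarnesol, via B-homofarnesyl-9-BBN 4 (not isolated)
Conditions: 9-BBN, THF, 0 °C → rt; then H2O2, aq NaOH, 0 °C
Reagents that add atoms: 9-borabicyclo[3.3.1]nonane, [H]B1C2CCCC1CCC2 (boron present only in 4); hydrogen peroxide, OO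
Why: Hydroboration–oxidation, in which the bulky dialkylborane adds only to the monosubstituted end of the diene with boron on the terminal carbon, should give the homoallylic alcohol and leave all trisubstituted olefins.

**Step 4**
Reactants: 5 (3E,7E)-homofarnesol
Product: 6 (E,E)-homofarnesyl iodide
Conditions: I2, PPh3, imidazole, CH2Cl2, 0 °C
Reagents that add atoms: iodine, II
Why: Appel-type iodination proceeds by SN2 displacement of the alkoxyphosphonium ion under buffered conditions that spare the olefins.

**Step 5**
Reactants: 6 (E,E)-homofarnesyl iodide; 7 methyl acetoacetate (excess)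
Product: 8 methyl (5E,9E)-2-acetyl-6,10,14-trimethylpentadeca-5,9,13-trienoate (racemic)
Conditions: K2CO3, DMF, 50 °C
Reagents that add atoms: none
Why: Acetoacetic ester alkylation of the soft enolate with a primary iodide joins the side chain to C1, excess 7 suppresses dialkylation, and the racemic centre formed is erased in step 6.

**Step 6**
Reactants: 8 methyl (5E,9E)-2-acetyl-6,10,14-trimethylpentadeca-5,9,13-trienoate
Product: 9 (Z)-enol triflate of 8 (OTf cis to CO2Me)
Conditions: saturated aq LiOH, Tf2O, toluene, 5 °C
Reagents that add atoms: triflic anhydride, O=S(=O)(C(F)(F)F)OS(=O)(=O)C(F)(F)F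
Why: O-sulfonylation of a β-keto ester enolate, in which lithium chelation between the enolate and ester oxygens fixes the Z-enolate, should place OTf cis to CO2Me and so later place C5 cis to the CH2OH carbon.

**Step 7**
Reactants: 9 (Z)-enol triflate
Product: 10 methyl (2Z)-2-homofarnesyl-3-methylpenta-2,4-dienoate (vinyl cis to CO2Me)
Conditions: tributyl(vinyl)stannane, Pd(PPh3)4 (cat.), LiCl, THF, reflux
Reagents that add atoms: tributyl(vinyl)stannane, C=C[Sn](CCCC)(CCCC)CCCC
Why: Stille coupling of an enol triflate proceeds with retention of olefin geometry and brings in C5 and C4 as a vinyl group.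

**Step 8**
Reactants: 10 methyl (2Z)-2-homofarnesyl-3-methylpenta-2,4-dienoate
Product: 11 (2Z)-2-homofarnesyl-3-methylpenta-2,4-dien-1-ol
Conditions: iBu2AlH, CH2Cl2, −78 °C; aq potassium sodium tartrate
Reagents that add atoms: none
Why: 1,2-Reduction of a conjugated ester with iBu2AlH gives the allylic alcohol without touching the diene or the chain olefins.

**Step 9**
Reactants: 12 δ-valerolactone
Product: 13 3,4-dihydro-2H-pyran-6-yl diphenyl phosphate
Conditions: KN(SiMe3)2 added to 12 and (PhO)2P(O)Cl, THF–DMPU, −78 °C
Reagents that add atoms: diphenyl chlorophosphate, O=P(Cl)(Oc1ccccc1)Oc1ccccc1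
Why: O-phosphorylation of the lactone enolate (ketene acetal phosphate formation) under internal-quench conditions outruns Claisen self-condensation.

**Step 10**
Reactants: 11 (2Z)-2-homofarnesyl-3-methylpenta-2,4-dien-1-ol; 13 3,4-dihydro-2H-pyran-6-yl diphenyl phosphate
Product: 15 (2Z)-5-(3,4-dihydro-2H-pyran-6-yl)-2-homofarnesyl-3-methylpent-2-en-1-ol, via bis-boron adduct 14 (not isolated)
Conditions: 9-BBN (2.2 equiv), THF, 0 °C → rt; then 13, PdCl2(dppf) (cat.), 3 M aq Cs2CO3, DMF, 50 °C; Et3N-deactivated silica
Reagents that add atoms: 9-borabicyclo[3.3.1]nonane, [H]B1C2CCCC1CCC2 (boron present only in 14)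
Why: Hydroboration followed by B-alkyl Suzuki–Miyaura coupling with a lactone-derived enol phosphate, in which 9-BBN adds only to the monosubstituted vinyl group (boron on C4, hydroxyl transiently borylated), forms C3–C4 and delivers the cyclic enol ether with its double bond fixed in the ring.

**Step 11**
Reactants: 15 (2Z)-5-(3,4-dihydro-2H-pyran-6-yl)-2-homofarnesyl-3-methylpent-2-en-1-ol
Product: 16 {(2S,3R)-3-[2-(3,4-dihydro-2H-pyran-6-yl)ethyl]-2-homofarnesyl-3-methyloxiran-2-yl}methanol
Conditions: Ti(OiPr)4 (cat.), L-(+)-diethyl tartrate (cat.), t-BuOOH, 4 Å MS, CH2Cl2, −25 °C; non-acidic work-up (aq NaOH–brine)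
Reagents that add atoms: tert-butyl hydroperoxide, CC(C)(C)OO
Why: In the Sharpless asymmetric epoxidation the titanium tartrate complex binds the allylic alcohol and oxidises only this olefin (chain olefins and the unbound enol ether are not activated), syn addition carries the Z geometry into the relative configuration of C1 and C6, and L-(+)-tartrate selects the face that gives the (2S,3R)-oxirane according to the empirical face rule.

**Step 12**
Reactants: 16 epoxy alcohol
Product: 17 tert-butyldimethylsilyl ether of 16
Conditions: TBSCl, imidazole, DMF, 0 °C → rt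
Reagents that add atoms: tert-butyldimethylsilyl chloride, CC(C)(C)[Si](C)(C)Cl
Why: Standard silylation of a primary alcohol under basic conditions leaves the oxirane and enol ether intact and removes the hydroxyl that would otherwise chelate the Lewis acid and steer opening towards C6.

**Step 13**
Reactants: 18 propanal
Product: 19 (Z)-trimethyl(prop-1-enyloxy)silane
Conditions: TMSOTf, Et3N, Et2O, 0 °C
Reagents that add atoms: trimethylsilyl trifluoromethanesulfonate, C[Si](C)(C)OS(=O)(=O)C(F)(F)F
Why: Soft enolisation–silylation of the aldehyde gives the enol silane, whose geometry is irrelevant because the centre it creates is erased later.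

**Step 14**
Reactants: 17 silylated epoxide; 19 (Z)-trimethyl(prop-1-enyloxy)silane
Product: 21 2-[(4aR,5R,6R)-5-(tert-butyldimethylsilyloxymethyl)-5-homofarnesyl-6-methyl-6-(trimethylsilyloxy)octahydro-2H-chromen-8a-yl]propanal (epimers at C8a and at the side-chain α-carbon), via oxocarbenium triflate 20 (not isolated)
Conditions: 19 (1.5 equiv), TMSOTf (0.2 equiv), 2,6-di-tert-butyl-4-methylpyridine (0.3 equiv), 4 Å MS, CH2Cl2, −78 °C; Et3N quench
Reagents that add atoms: trimethylsilyl trifluoromethanesulfonate, C[Si](C)(C)OS(=O)(=O)C(F)(F)F (silyl group and counter-ion of 20; returned on capture)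
Why: Proposed new method: TMSOTf silylates the oxirane oxygen, the enol-ether β-carbon (C2) attacks the CH2OTBS-bearing oxirane carbon (C1) from the rear with release of ring strain, and the resulting bicyclic oxocarbenium ion 20 (C3=O+) is captured at C3 by enol silane 19, whose silyl group returns to triflate, so that the cascade is catalytic in TMSOTf and loses no atom. The closest known reaction types are the Lewis-acid-promoted epoxide-initiated cation–olefin cyclisation terminated by an enol ether and the TMSOTf-catalysed Mukaiyama addition of enol silanes to ketal-derived oxocarbenium ions; new are their merger in one flask and the opening of a tetrasubstituted oxirane at its oxymethyl-bearing carbon. The one ring closed, the carbocycle C1–C6, forms in a 6-endo mode with respect to both the oxirane and the enol-ether double bond through a chair, the topology of the first ring closure of epoxy-polyene cyclisations. C6 keeps its epoxidation-derived configuration because its C–O bond is not broken, C1 is set by stereospecific inversion, C2 is set by the ring-locked geometry of the dihydropyran double bond (arm carbon trans to C4), which places the arm equatorial and cis to CH2OTBS and is also the more stable arrangement should 20 lose and regain its C2 proton, and the two centres made in the capture (C3, Cα) need no control because step 15 erases them. The step needs cleavage of C1–O rather than C6–O and reaction of the enol ether rather than of the three trisubstituted olefins: attack of C2 on C6 would be a five-membered enol-endo closure in which the π-orbital cannot reach the rear of the C–O bond, the enol ether is by orders of magnitude the best π-nucleophile present, and a silyl rather than an acyl group on the oxymethyl keeps the inductive bias against C1 small. Low temperature, a hindered pyridine as proton trap and a non-ionising solvent should suppress unassisted ionisation at C6, semipinacol shifts and proton-initiated polyene cyclisation.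

**Step 15**
Reactants: 21 β-pyranyloxy aldehyde
Product: 22 bis-silyl iridal (C1–CH2OTBS, C6–OTMS, free 3-hydroxypropyl arm, Z-enal; 2S,3R,4R in cyclohexylidene numbering)
Conditions: DBU, CH2Cl2, 0 °C → rt
Reagents that add atoms: none
Why: E1cB (retro-oxa-Michael) elimination, in which deprotonation at Cα expels the tertiary pyranyl alkoxide, unmasks the hydroxypropyl arm and the tetrasubstituted enal at once, and allylic 1,3-strain places the slimmer formyl group on the side of the branched C2 (Z) while reversible oxa-Michael re-addition lets the geometry settle to this isomer.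

**Step 16**
Reactants: 22 bis-silyl iridal
Product: 23 iridal, (Z)-2-[(2S,3R,4R)-4-hydroxy-3-(hydroxymethyl)-2-(3-hydroxypropyl)-4-methyl-3-homofarnesylcyclohexylidene]propanal
Conditions: Bu4NF, AcOH, THF, 0 °C → rt
Reagents that add atoms: none
Why: Fluoride-mediated desilylation buffered with acetic acid cleaves both silyl ethers without base-induced epimerisation at the γ-position C2 or isomerisation of the enal.

**Compound list**

| No. | Name | SMILES | Role |
|---|---|---|---|
| 1 | (2E,6E)-farnesol | CC(C)=CCC/C(C)=C/CC/C(C)=C/CO | starting material |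
| 2 | (2E,6E)-farnesal | CC(C)=CCC/C(C)=C/CC/C(C)=C/C=O | intermediate |
| 3 | (3E,7E)-4,8,12-trimethyltrideca-1,3,7,11-tetraene | CC(C)=CCC/C(C)=C/CC/C(C)=C/C=C | intermediate |
| 4 | B-homofarnesyl-9-BBN | CC(C)=CCC/C(C)=C/CC/C(C)=C/CCB1C2CCCC1CCC2 | intermediate (not isolated) |
| 5 | (3E,7E)-homofarnesol | CC(C)=CCC/C(C)=C/CC/C(C)=C/CCO | intermediate |
| 6 | (E,E)-homofarnesyl iodide, (6E,10E)-13-iodo-2,6,10-trimethyltrideca-2,6,10-triene | CC(C)=CCC/C(C)=C/CC/C(C)=C/CCI | intermediate |
| 7 | methyl acetoacetate | CC(=O)CC(=O)OC | starting material |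
| 8 | methyl (5E,9E)-2-acetyl-6,10,14-trimethylpentadeca-5,9,13-trienoate (racemic) | CC(C)=CCC/C(C)=C/CC/C(C)=C/CCC(C(C)=O)C(=O)OC | intermediate |
| 9 | methyl (2Z,5E,9E)-6,10,14-trimethyl-2-[1-(trifluoromethylsulfonyloxy)ethylidene]pentadeca-5,9,13-trienoate | CC(C)=CCC/C(C)=C/CC/C(C)=C/CC/C(C(=O)OC)=C(\C)OS(=O)(=O)C(F)(F)F | intermediate |
| 10 | methyl (2Z)-2-homofarnesyl-3-methylpenta-2,4-dienoate | CC(C)=CCC/C(C)=C/CC/C(C)=C/CC/C(C(=O)OC)=C(\C)C=C | intermediate |
| 11 | (2Z)-2-homofarnesyl-3-methylpenta-2,4-dien-1-ol | CC(C)=CCC/C(C)=C/CC/C(C)=C/CC/C(CO)=C(\C)C=C | intermediate |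
| 12 | δ-valerolactone | O=C1CCCCO1 | starting material |
| 13 | 3,4-dihydro-2H-pyran-6-yl diphenyl phosphate | O=P(OC1=CCCCO1)(Oc1ccccc1)Oc1ccccc1 | intermediate |
| 14 | bis-boron adduct (C4–B alkylborane, O-borinate) | CC(C)=CCC/C(C)=C/CC/C(C)=C/CC/C(COB1C2CCCC1CCC2)=C(\C)CCB1C2CCCC1CCC2 | intermediate (not isolated) |
| 15 | (2Z)-5-(3,4-dihydro-2H-pyran-6-yl)-2-homofarnesyl-3-methylpent-2-en-1-ol | CC(C)=CCC/C(C)=C/CC/C(C)=C/CC/C(CO)=C(\C)CCC1=CCCCO1 | intermediate |
| 16 | {(2S,3R)-3-[2-(3,4-dihydro-2H-pyran-6-yl)ethyl]-2-homofarnesyl-3-methyloxiran-2-yl}methanol | CC(C)=CCC/C(C)=C/CC/C(C)=C/CC[C@@]1(CO)O[C@]1(C)CCC2=CCCCO2 | intermediate |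
| 17 | tert-butyldimethylsilyl ether of 16 | CC(C)=CCC/C(C)=C/CC/C(C)=C/CC[C@@]1(CO[Si](C)(C)C(C)(C)C)O[C@]1(C)CCC2=CCCCO2 | intermediate |
| 18 | propanal | CCC=O | starting material |
| 19 | (Z)-trimethyl(prop-1-enyloxy)silane | C/C=C\O[Si](C)(C)C | intermediate |
| 20 | (4aR,5R,6R)-bicyclic oxocarbenium triflate (C3=O+, C6–OTMS) | CC(C)=CCC/C(C)=C/CC/C(C)=C/CC[C@]1(CO[Si](C)(C)C(C)(C)C)[C@H]2CCC[O+]=C2CC[C@@]1(C)O[Si](C)(C)C.[O-]S(=O)(=O)C(F)(F)F | intermediate (not isolated) |
| 21 | 2-[(4aR,5R,6R)-5-(tert-butyldimethylsilyloxymethyl)-5-homofarnesyl-6-methyl-6-(trimethylsilyloxy)octahydro-2H-chromen-8a-yl]propanal (epimers at C8a and side-chain α-carbon) | CC(C)=CCC/C(C)=C/CC/C(C)=C/CC[C@]1(CO[Si](C)(C)C(C)(C)C)[C@H]2CCCOC2(C(C)C=O)CC[C@@]1(C)O[Si](C)(C)C | intermediate |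
| 22 | bis-silyl iridal | CC(C)=CCC/C(C)=C/CC/C(C)=C/CC[C@]1(CO[Si](C)(C)C(C)(C)C)[C@@H](CCCO)/C(=C(/C)C=O)CC[C@@]1(C)O[Si](C)(C)C | intermediate |
| 23 | iridal | CC(C)=CCC/C(C)=C/CC/C(C)=C/CC[C@]1(CO)[C@@H](CCCO)/C(=C(/C)C=O)CC[C@@]1(C)O | target |

**Step count**

Total step count: 16. Longest linear sequence: 14 (steps 1–8, 10–12, 14–16).

**Steps most likely to fail**

1. **Step 14.** Three things may go wrong.
   - Capture of the oxocarbenium ion by the enol silane may be slower than proton loss or oligomerisation of the enol ether.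
   - The enol silane may attack the activated oxirane directly.
   - Unassisted ionisation at C6 may lead to rearrangement.

   The fallback uses known chemistry only, sets out from 17 and returns at 21, and separates ring closure from C3–Cα bond formation. Stoichiometric MeAlCl2 (CH2Cl2, −78 °C) is the established promoter for epoxide-initiated cyclisations that end on an enol ether. With aqueous work-up it should give hydroxy ketone F1, in equilibrium with its bicyclic hemiketal. MeOH with pyridinium p-toluenesulfonate closes this to methyl ketal F2. 1-(Trimethylsilyl)imidazole protects the tertiary alcohol to give silyl ether F3. TMSOTf-catalysed Mukaiyama-type substitution of the ketal methoxy group by 19 then gives 21.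

2. **Step 11.** Oxygen transfer to a tetrasubstituted olefin with a cis substituent may be slow and insufficiently face-selective. The acid-sensitive enol ether may also suffer solvolysis or peroxide addition in the presence of Ti(OiPr)4 and t-BuOOH. The fallback sets out from 11 and returns at 17, and installs the enol ether only after the oxidation. Sharpless epoxidation of dienol 11 with L-(+)-diethyl tartrate gives vinyl epoxy alcohol F4. TBSCl and imidazole give silyl ether F5. 9-BBN adds to the vinyl group to give borane F6, which is coupled with 13 under the conditions of step 10 to give 17.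

3. **Step 15.** The elimination may show poor geometric selectivity, and γ-deprotonation of the enal by base may erode the configuration at C2. The fallback sets out from 21 and returns at 23, and changes the opening from anionic to cationic. TMSOTf and Et3N convert 21 into enol silane F7. A catalytic amount of TMSOTf (CH2Cl2, −78 → −40 °C) then silylates the pyran oxygen, and the enol silane expels it. This is the Lewis-acid β-alkoxy elimination known from acetal–enol ether chain extension of polyene aldehydes. It should give tris-silyl ether F8 with no base present. The conditions of step 16 convert F8 into 23.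

**Further compounds**

F1 | step 14 | (2R,3R,4R)-3-(tert-butyldimethylsilyloxymethyl)-4-hydroxy-2-(3-hydroxypropyl)-3-homofarnesyl-4-methylcyclohexanone | CC(C)=CCC/C(C)=C/CC/C(C)=C/CC[C@]1(CO[Si](C)(C)C(C)(C)C)[C@@H](CCCO)C(=O)CC[C@@]1(C)O
F2 | step 14 | (4aR,5R,6R)-5-(tert-butyldimethylsilyloxymethyl)-5-homofarnesyl-8a-methoxy-6-methyloctahydro-2H-chromen-6-ol | CC(C)=CCC/C(C)=C/CC/C(C)=C/CC[C@]1(CO[Si](C)(C)C(C)(C)C)[C@H]2CCCOC2(OC)CC[C@@]1(C)O
F3 | step 14 | trimethylsilyl ether of F2 | CC(C)=CCC/C(C)=C/CC/C(C)=C/CC[C@]1(CO[Si](C)(C)C(C)(C)C)[C@H]2CCCOC2(OC)CC[C@@]1(C)O[Si](C)(C)C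
F4 | step 11 | [(2S,3R)-3-ethenyl-2-homofarnesyl-3-methyloxiran-2-yl]methanol | CC(C)=CCC/C(C)=C/CC/C(C)=C/CC[C@@]1(CO)O[C@]1(C)C=C
F5 | step 11 | tert-butyldimethylsilyl ether of F4 | CC(C)=CCC/C(C)=C/CC/C(C)=C/CC[C@@]1(CO[Si](C)(C)C(C)(C)C)O[C@]1(C)C=C
F6 | step 11 | 9-BBN adduct of F5 (boron on C4) | CC(C)=CCC/C(C)=C/CC/C(C)=C/CC[C@@]1(CO[Si](C)(C)C(C)(C)C)O[C@]1(C)CCB2C3CCCC2CCC3
F7 | step 15 | trimethylsilyl enol ether of 21 | CC(C)=CCC/C(C)=C/CC/C(C)=C/CC[C@]1(CO[Si](C)(C)C(C)(C)C)[C@H]2CCCOC2(C(C)=CO[Si](C)(C)C)CC[C@@]1(C)O[Si](C)(C)C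
F8 | step 15 | tris-silyl iridal (arm O-TMS, C6 O-TMS, C1 CH2O-TBS) | CC(C)=CCC/C(C)=C/CC/C(C)=C/CC[C@]1(CO[Si](C)(C)C(C)(C)C)[C@@H](CCCO[Si](C)(C)C)/C(=C(/C)C=O)CC[C@@]1(C)O[Si](C)(C)C
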